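The impurity is what I watch in the autumn flask, which is followed here up to the moment of choice.

common to all: left-handed substrate 0.80 M; right-handed substrate 0.80 M; free catalyst 40 mM; impurity 41 mM
- autumn: partner 1.2 M; temperature 5 °C; the very flask that is asked about, followed so far
- summer: partner 1.2 M; temperature 0 °C; run made earlier
- flask: partner 1.20 M; temperature 5 °C; time 2.5 h

| run | time / min | left-handed product / % |
|---|---|---|
| autumn | 8.00 | 3.3 |
| autumn | 25.0 | 6.3 |
| autumn | 40.0 | 7.8 |
| autumn | 60.0 | 9.0 |
| autumn | 90.0 | 10.1 |
| autumn | 120 | 10.5 |
| autumn | 150 | 11.4 |
| summer | 8.00 | 2.2 |
| summer | 25.0 | 5.6 |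
| summer | 40.0 | 6.4 |
| summer | 60.0 | 8.4 |
| summer | 90.0 | 9.4 |
| summer | 120 | 9.9 |
| summer | 150 | 10.7 |

(each reading ± 0.5 percentage points)

- Monday's: at 2.5 h raise the temperature by 15 K, then wait 80 min
- Friday's: at 2.5 h take out 90% of the left-handed product then present, then wait 80 min
- Sunday's: at 2.5 h add free catalyst, 50.0% of the amount charged, then wait 80 min
- Tuesday's: change nothing and wait 80 min more

- free catalyst is single-handed; left-handed substrate and right-handed substrate are mirror images of each other, charged as a racemate, each of them at the stated concentration
- what is taken out of left-handed product is counted as made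
- additions bring no volume worth counting

* left-handed product, in percent of the left-handed substrate and right-handed substrate together first charged, at 2.5 h
* the option that brings most further left-handed product ("none" if no option brings more than 2 percentage points) (Monday's / Friday's / Sunday's / Tuesday's / none)
* left-handed product present, with what was taken out counted in, in percent of the left-handed substrate and right-handed substrate together first charged, after Sunday's
* left-handed product present, with what was taken out counted in, in percent of the left-handed substrate and right-handed substrate together first charged, after Tuesday's

In the autumn run the first 8.00 min give 3.3%, but the next 17.0 min give 3 percentage points, so I read the catalyst as dying, and the impurity is charged at 41 mM beside 40 mM of free catalyst. Counting one impurity for one catalyst, as my own supposition, the autumn flask stands at −1.00 mM and Sunday's at 19.0 mM: that is the catalyst margin, the free catalyst charged in sum less the impurity charged in sum. The late pace, held for 80 min, gives 1.7 points, which is less than the 2 points asked for.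

The margin brackets Sunday's. For a floor I share the first pace over the whole charge and run 19.0 mM at it for 80 min, cut to the 84.8% of partner I reckon left, and add this to the last reading: 24.7%. For a ceiling I grant those first minutes' catalyst half strength on average and drop the partner cut: 42.7%.

The forecast speaks of “catalyst being killed second-order by the almost equimolar impurity” and gives 11.3% now, Sunday's as best, 24.5% after Sunday's and 12.4% after Tuesday's. Its Sunday's figure stands 0.20 points below my floor, a floor resting on one reading of 3.3% that scatters by 0.5 points.

The flask gives 11.1% at 2.5 h, Sunday's as best, 25.4% after Sunday's and 11.6% after Tuesday's.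

    free catalyst + left-handed substrate ⇌ catalyst intermediate A (K = 15.0 /M, k = 0.220 /M/s, Ea = 41.0 kJ/mol, ΔH = −33.0 kJ/mol)
    free catalyst + right-handed substrate ⇌ catalyst intermediate B (K = 0.320 /M, k = 0.0410 /M/s, Ea = 61.0 kJ/mol, ΔH = −46.0 kJ/mol)
    partner + catalyst intermediate A → free catalyst + left-handed product (k = 0.00390 /M/s, Ea = 71.0 kJ/mol)
    partner + catalyst intermediate B → free catalyst + right-handed product (k = 1.80 × 10⁻⁴ /M/s, Ea = 69.0 kJ/mol)
    free catalyst + impurity → spent catalyst A (k = 0.490 /M/s, Ea = 41.0 kJ/mol)
    partner + free catalyst → spent catalyst B (k = 2.80 × 10⁻⁴ /M/s, Ea = 68.0 kJ/mol)
    (constants at 5 °C)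

So the autumn flask's 25.4% lies inside my bracket, and Sunday's brings 14 points against 0.71 points for Monday's. At 150 min the partner has turned 3.94% of the catalyst into spent catalyst B, which takes the margin 19.0 mM down to 17.4 mM.

In the neighbour flask with 0.16 M of impurity the margin is −120 mM, so I expect no working catalyst and that much impurity over. The computed neighbour flask at 150 min holds free catalyst 0%, impurity 120 mM and left-handed product 1.50%.

The data were generated by integration with constants of no real substance; the scatter is artificial.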